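Retrosynthetic cuts: the C5-OH/C6-isovaleryl pair is first read as a reductively opened 2,2-dimethyldihydropyran-4-one (extra bond O5–CMe2, ring C). Then O1–C2 and C3–C4 of dihydropyran ring B are cut together (retro-[4+2]). Last, C4–C4a (formaldehyde), C8–CHO (formylation) and the C6–acyl and O–CMe2 bonds (3,3-dimethylacrylic acid) lead back to phloroglucinol.
Enabling feature: ring B is O1–C2(spiro, fully substituted)–C3H2–C4H2–C4a=C8a. O1, C8a, C4a and C4 are an o-quinone methide of benzene ring A, and C3–C2 are the exocyclic CH2=C of β-pinene, whose two pinane rings sit unchanged on C2.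
Forward order: ring A (bought) → temporary ring C → formyl group → ring B, the last ring of the skeleton, closed onto the bought pinane rings → ring C opened and saturated to the isovaleryl ketone.
Helper: ring C turns the phenol oxygen beside the ketone into an ether, so only the oxygen beside the formyl group can become O1. It also carries the side chain at the enone oxidation level until the last step.
Stereochemistry: C1' and C5' are bought with (1S,5S)-(−)-β-pinene. The spiro carbon is set in the cycloaddition by attack on the alkene face remote from the CMe2 bridge.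

Key step: step 3

Remark: locants of 4–6, 8 and 9 follow chroman-4-one, those of 10 follow pyrano[2,3-f]chromene, and those of 11 and 12 follow chroman; primed locants are pinane positions. Assumption: commercial (−)-β-pinene is taken as enantiomerically pure, and its purity passes unchanged into 12.

Step 1
Reactants: 1 phloroglucinol; 2 3,3-dimethylacrylic acid
Product: 4 5,7-dihydroxy-2,2-dimethylchroman-4-one, via aryl enone 3 (not isolated)
Conditions: P2O5, MeSO3H, 70 °C
Reagents that add atoms: none
Why: Friedel–Crafts acylation of the threefold-symmetric, highly activated arene gives enone 3, whose ortho hydroxyl closes ring C by an acid-catalysed 6-endo-trig oxa-Michael addition, so one operation installs all five side-chain carbons and turns exactly one of the two ketone-flanking phenols into an ether; no stereocentre is formed.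

Step 2
Reactants: 4 5,7-dihydroxy-2,2-dimethylchroman-4-one
Product: 6 5,7-dihydroxy-2,2-dimethyl-4-oxochroman-6-carbaldehyde, via aryl iminium chloride 5 (not isolated)
Conditions: POCl3 (1.1 equiv), DMF, EtOAc, 0 °C to rt; then H2O
Reagents that add atoms: N,N-dimethylformamide, CN(C)C=O; water, O
Why: Vilsmeier–Haack formylation as practised on acylphloroglucinols: the chloroiminium ion should attack C6, which is flanked by the two free hydroxyls and para to the ring ether oxygen, rather than C8, while one equivalent of reagent, the deactivating first formyl group and the low temperature should prevent a second attack or reaction at the chelated ketone, and water hydrolyses 5.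

Step 3
Reactants: 6 5,7-dihydroxy-2,2-dimethyl-4-oxochroman-6-carbaldehyde; 7 (1S,5S)-(−)-β-pinene
Product: 10 (1'R,2'R,5'S)-5-hydroxy-2,2,6',6'-tetramethyl-4-oxo-3,4,9,10-tetrahydro-2H-spiro[pyrano[2,3-f]chromene-8,2'-bicyclo[3.1.1]heptane]-6-carbaldehyde, via hydroxymethylphenol 8 (not isolated), via o-quinone methide 9 (not isolated)
Conditions: (CH2O)n, NaOAc, AcOH, 90 °C, sealed tube, excess 7
Reagents that add atoms: paraformaldehyde (reacts as formaldehyde), C=O
Why: Formaldehyde condenses at C8, the only open carbon of ring A, to give 8, which loses water across C8 and the C7 hydroxyl to form o-quinone methide 9, an electron-poor 1-oxadiene (O=C7–C8=CH2) that adds to the exocyclic alkene of 7 in an inverse-electron-demand hetero-Diels–Alder reaction; the closest known reaction type is the three-component Knoevenagel/hetero-Diels–Alder coupling of formyl- and acylphloroglucinols with aldehydes and terpene alkenes. Ring B closes in an intermolecular, concerted but asynchronous [4+2] mode that makes the C3–C4 and O1–C2 bonds (target locants) in one event. The orientation follows the polarisation of both partners: the electrophilic methide carbon bonds to the unsubstituted alkene terminus, positive charge builds at the fully substituted pinane carbon, and the oxygen closes onto it. The only new stereocentre, the spiro carbon, is controlled by the pinane cage, because the CMe2 bridge screens one alkene face and both bonds therefore form on the face of the CH2 bridge, which places O1 anti to the CMe2 bridge (R) and leaves C1' and C5' untouched. The step needs selectivity between the two oxygens that flank the methide carbon, and ring C secures it: the oxygen beside the ketone is an ether that cannot become a carbonyl by tautomerisation, so only the oxygen beside the formyl group can end as O1. Excess 7 and the acetate buffer should favour cycloaddition over oligomerisation of 9, ene-type addition and acid isomerisation of 7.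

Step 4
Reactants: 10 (1'R,2'R,5'S)-5-hydroxy-2,2,6',6'-tetramethyl-4-oxo-3,4,9,10-tetrahydro-2H-spiro[pyrano[2,3-f]chromene-8,2'-bicyclo[3.1.1]heptane]-6-carbaldehyde
Product: 12 Euglobal G3, via ring-opened enone 11 (not isolated)
Conditions: KOtBu (3 equiv), THF/t-BuOH, rt; then H2 (1 atm), 10% Pd/C, rt; AcOH quench at 0 °C
Reagents that add atoms: none
Why: tert-Butoxide ionises the C5 phenol and enolises C3, the enolate expels the aryloxide that is para to the formyl and ortho to the keto group (E1cB retro-oxa-Michael opening, the known behaviour of chroman-4-ones, 2,2-dimethyl ones included, in alkali), ionisation of the freed phenol holds the equilibrium on the side of 11, and Pd/C–H2 saturates the enone irreversibly as in the alkaline hydrogenation of flavanones to dihydrochalcones, while the phenoxide-deactivated aldehyde and ketone, the base-stable spiro ether and the three stereocentres should stay untouched.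

Compound list
1 | phloroglucinol (benzene-1,3,5-triol) | Oc1cc(O)cc(O)c1 | starting material
2 | 3,3-dimethylacrylic acid (3-methylbut-2-enoic acid) | CC(C)=CC(=O)O | starting material
3 | 3-methyl-1-(2,4,6-trihydroxyphenyl)but-2-en-1-one | CC(C)=CC(=O)c1c(O)cc(O)cc1O | intermediate
4 | 5,7-dihydroxy-2,2-dimethylchroman-4-one | CC1(C)CC(=O)c2c(O)cc(O)cc2O1 | intermediate
5 | N-[(5,7-dihydroxy-2,2-dimethyl-4-oxochroman-6-yl)methylidene]-N-methylmethanaminium chloride | CC1(C)CC(=O)c2c(O)c(C=[N+](C)C)c(O)cc2O1.[Cl-] | intermediate
6 | 5,7-dihydroxy-2,2-dimethyl-4-oxochroman-6-carbaldehyde | CC1(C)CC(=O)c2c(O)c(C=O)c(O)cc2O1 | intermediate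
7 | (1S,5S)-(−)-β-pinene (6,6-dimethyl-2-methylidenebicyclo[3.1.1]heptane) | C=C1CC[C@H]2C[C@@H]1C2(C)C | starting material
8 | 5,7-dihydroxy-8-(hydroxymethyl)-2,2-dimethyl-4-oxochroman-6-carbaldehyde | CC1(C)CC(=O)c2c(O)c(C=O)c(O)c(CO)c2O1 | intermediate
9 | 5-hydroxy-2,2-dimethyl-8-methylidene-4,7-dioxo-3,4,7,8-tetrahydro-2H-chromene-6-carbaldehyde (o-quinone methide) | CC1(C)CC(=O)C2=C(O1)C(=C)C(=O)C(C=O)=C2O | intermediate
10 | (1'R,2'R,5'S)-5-hydroxy-2,2,6',6'-tetramethyl-4-oxo-3,4,9,10-tetrahydro-2H-spiro[pyrano[2,3-f]chromene-8,2'-bicyclo[3.1.1]heptane]-6-carbaldehyde (O7 anti to the CMe2 bridge) | CC1(C)CC(=O)c2c(O)c(C=O)c3c(c2O1)CC[C@@]4(CC[C@H]5C[C@@H]4C5(C)C)O3 | intermediate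
11 | (1'R,2R,5'S)-5,7-dihydroxy-6',6'-dimethyl-6-(3-methylbut-2-enoyl)spiro[chroman-2,2'-bicyclo[3.1.1]heptane]-8-carbaldehyde (in the flask as its dipotassium bis-phenoxide) | CC(C)=CC(=O)c1c(O)c(C=O)c2c(c1O)CC[C@@]1(CC[C@H]3C[C@@H]1C3(C)C)O2 | intermediate
12 | Euglobal G3, (1'R,2R,5'S)-5,7-dihydroxy-6',6'-dimethyl-6-(3-methylbutanoyl)spiro[chroman-2,2'-bicyclo[3.1.1]heptane]-8-carbaldehyde | CC(C)CC(=O)c1c(O)c(C=O)c2c(c1O)CC[C@@]1(CC[C@H]3C[C@@H]1C3(C)C)O2 | target

Total step count: 4. Longest linear sequence: 4 steps (1 → 4 → 6 → 10 → 12).

Steps most likely to fail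

Step 4. The retro-oxa-Michael opening may be slow or incomplete. Ring C may reclose on acidification before the alkene is saturated. Adventitious water may cleave the side chain by retro-aldol loss of acetone, and the formyl group may be over-reduced. The fallback separates opening from reduction and passes through an isolable open-chain compound. It sets out from 10. KOtBu in THF followed by Ac2O should trap the opened bis-phenoxide as the ring-opened enone diacetate F1, which cannot reclose. Hydrogenation under neutral conditions (H2, Pd/C, EtOAc) should give the saturated diacetate F2. K2CO3 in MeOH should then remove both acetates, and the route is rejoined at 12.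

Step 3. Acid may isomerise 7, or free formaldehyde may consume it in a Prins or carbonyl-ene reaction. The quinone methide may oligomerise, ene-type addition may compete with cycloaddition, and facial selectivity may be incomplete. The fallback uses an isolated precursor that needs neither acid nor free formaldehyde. It sets out from 6. A Mannich reaction with CH2(NMe2)2 in dioxane should give the C8 Mannich base F3. Heating F3 with excess 7 in toluene under a slow N2 sweep should eliminate the amine thermally to the same quinone methide 9, and the route is rejoined at 10.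

Step 2. Site selectivity between C6 and C8 may be poor, a second formylation may occur, or the ketone α-carbon may undergo chloroformylation. The fallback replaces intrinsic preference with direction by a single free phenol. It sets out from 4. Selective benzylation of the non-chelated C7 hydroxyl (BnBr, K2CO3, acetone) should give the 7-benzyl ether F4. The remaining C5 phenol then directs an ortho-specific formylation (MgCl2, Et3N, (CH2O)n, MeCN, reflux) to C6, its only open ortho carbon, to give the benzylated aldehyde F5. Hydrogenolysis (H2, Pd/C, EtOAc) rejoins the route at 6.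

Further compounds
F1 | step 4 | (1'R,2R,5'S)-8-formyl-6',6'-dimethyl-6-(3-methylbut-2-enoyl)spiro[chroman-2,2'-bicyclo[3.1.1]heptane]-5,7-diyl diacetate | CC(C)=CC(=O)c1c(OC(C)=O)c(C=O)c2c(c1OC(C)=O)CC[C@@]1(CC[C@H]3C[C@@H]1C3(C)C)O2
F2 | step 4 | (1'R,2R,5'S)-8-formyl-6',6'-dimethyl-6-(3-methylbutanoyl)spiro[chroman-2,2'-bicyclo[3.1.1]heptane]-5,7-diyl diacetate | CC(C)CC(=O)c1c(OC(C)=O)c(C=O)c2c(c1OC(C)=O)CC[C@@]1(CC[C@H]3C[C@@H]1C3(C)C)O2
F3 | step 3 | 8-[(dimethylamino)methyl]-5,7-dihydroxy-2,2-dimethyl-4-oxochroman-6-carbaldehyde | CC1(C)CC(=O)c2c(O)c(C=O)c(O)c(CN(C)C)c2O1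
F4 | step 2 | 7-(benzyloxy)-5-hydroxy-2,2-dimethylchroman-4-one | CC1(C)CC(=O)c2c(O)cc(OCc3ccccc3)cc2O1
F5 | step 2 | 7-(benzyloxy)-5-hydroxy-2,2-dimethyl-4-oxochroman-6-carbaldehyde | CC1(C)CC(=O)c2c(O)c(C=O)c(OCc3ccccc3)cc2O1
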